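**Plan**
- Retrosynthesis: the three MOM ethers come off last, and the C2–H bond, which carries the only stereocenter, is cut back to the achiral flavone 17.
- Ring C is a three-carbon bridge C2–C3–C4 between O1 and C4a of ring A. C4 is a carbonyl carbon that CO can supply and C2–C3 are the two carbons of a ring B acetylene, so ring C is cut at C4a–C4, C4–C3 and O1–C2 into iodophenol 3, CO and alkyne 13.
- Alkyne 13 is cut at the triple bond (from an aldehyde), at C8–prenyl (para-Claisen–Cope shift of an O-prenyl ether) and at the pyran ring (prenal annulation of 2,4-dihydroxybenzaldehyde). Iodophenol 3 goes back to phloroglucinol.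
- Forward order: the pyran ring of the chromene first, then the prenyl group, the MOM ether and the alkyne; ring A separately as the iodophenol; then ring C by the three-component annulation.
- Stereochemistry: 2S is set by a ligand-controlled copper hydride conjugate reduction of the flavone C2–C3 bond; the only later step is acidic and does not touch C2.

Key step: step 8

Assumption: the facial sense of the copper hydride reduction is taken from the model for β-substituted cyclic enones; (S)-DTBM-SEGPHOS is written for 2S, and its mirror image is to be used should the sense prove opposite.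

**Route**

Step 1
Reactants: 1 phloroglucinol
Product: 2 3,5-bis(methoxymethoxy)phenol
Conditions: MOMCl (2.1 equiv), i-Pr2NEt (2.5 equiv), DMF, 0 °C to rt; chromatography
Reagents that add atoms: chloromethyl methyl ether, COCCl
Why: MOM ether formation on a phenol with a hindered amine base is routine; with two equivalents the bis-ether should be the main component of a statistical mixture from which it is separated, the threefold symmetry of 1 making all bis-ethers identical.

Step 2
Reactants: 2 3,5-bis(methoxymethoxy)phenol
Product: 3 2-iodo-3,5-bis(methoxymethoxy)phenol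
Conditions: BnMe3N·ICl2 (1.0 equiv), NaHCO3, CH2Cl2–MeOH, 0 °C to rt
Reagents that add atoms: benzyltrimethylammonium dichloroiodate, C[N+](C)(C)Cc1ccccc1.Cl[I-]Cl
Why: Electrophilic aromatic iodination under bicarbonate buffer, which keeps the MOM acetals intact; attack ortho to the free OH (two equivalent sites, each also para to a MOM ether) is expected to prevail over the single site between the two MOM ethers, as is known for 3,5-dialkoxyphenols with this reagent.

Step 3
Reactants: 4 2,4-dihydroxybenzaldehyde; 5 3-methylbut-2-enal
Product: 7 5-hydroxy-2,2-dimethyl-2H-chromene-6-carbaldehyde, via ortho-quinone methide 6 (not isolated)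
Conditions: pyridine, 140 °C (sealed tube)
Reagents that add atoms: none
Why: Base-mediated chromenylation (aldol-type condensation, dehydration, oxa-6π electrocyclization): C3 between the two OH groups is the most nucleophilic carbon, loss of water gives 6, and the pyran closes on the oxygen derived from the non-chelated 4-OH, so the angular chromene with its OH hydrogen-bonded to the aldehyde should result.

Step 4
Reactants: 7 5-hydroxy-2,2-dimethyl-2H-chromene-6-carbaldehyde; 8 1-bromo-3-methylbut-2-ene
Product: 9 2,2-dimethyl-5-(3-methylbut-2-enyloxy)-2H-chromene-6-carbaldehyde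
Conditions: K2CO3, DMF, 40 °C
Reagents that add atoms: none
Why: Williamson ether synthesis; the only phenol is deprotonated by carbonate in DMF and alkylated at oxygen by the primary allylic bromide in SN2 fashion.

Step 5
Reactants: 9 2,2-dimethyl-5-(3-methylbut-2-enyloxy)-2H-chromene-6-carbaldehyde
Product: 11 5-hydroxy-2,2-dimethyl-8-(3-methylbut-2-enyl)-2H-chromene-6-carbaldehyde, via ortho-dienone 10 (not isolated)
Conditions: PhNEt2, 200 °C (sealed tube, argon)
Reagents that add atoms: none
Why: Aromatic Claisen rearrangement followed by Cope rearrangement (para-Claisen): both ortho carbons (C4a, C6) are substituted, so dienone 10 from the first [3,3] shift (drawn at C6; the C4a dienone leads to the same product) cannot enolize and passes the allyl unit on to the free para carbon C8 by a second [3,3] shift, the double allylic inversion restoring the linear prenyl group before tautomerization to the phenol.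

Step 6
Reactants: 11 5-hydroxy-2,2-dimethyl-8-(3-methylbut-2-enyl)-2H-chromene-6-carbaldehyde
Product: 12 5-(methoxymethoxy)-2,2-dimethyl-8-(3-methylbut-2-enyl)-2H-chromene-6-carbaldehyde
Conditions: NaH, MOMCl, DMF, 0 °C
Reagents that add atoms: chloromethyl methyl ether, COCCl
Why: MOM ether formation on the sodium phenoxide; the hydride breaks the hydrogen bond to the aldehyde that makes amine bases sluggish with this phenol.

Step 7
Reactants: 12 5-(methoxymethoxy)-2,2-dimethyl-8-(3-methylbut-2-enyl)-2H-chromene-6-carbaldehyde
Product: 13 6-ethynyl-5-(methoxymethoxy)-2,2-dimethyl-8-(3-methylbut-2-enyl)-2H-chromene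
Conditions: dimethyl (1-diazo-2-oxopropyl)phosphonate, K2CO3, MeOH, rt
Reagents that add atoms: dimethyl (1-diazo-2-oxopropyl)phosphonate, CC(=O)C(=[N+]=[N-])P(=O)(OC)OC
Why: Seyferth–Gilbert homologation in the Bestmann–Ohira variant: the diazomethylphosphonate anion formed by methanolysis adds to the aldehyde, Horner–Wadsworth–Emmons-type elimination gives a diazoalkene, and loss of N2 with a 1,2-hydrogen shift gives the terminal alkyne under conditions that leave the MOM ether and both alkenes untouched.

Step 8
Reactants: 3 2-iodo-3,5-bis(methoxymethoxy)phenol; 14 carbon monoxide; 13 6-ethynyl-5-(methoxymethoxy)-2,2-dimethyl-8-(3-methylbut-2-enyl)-2H-chromene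
Product: 17 5,7-bis(methoxymethoxy)-2-[5-(methoxymethoxy)-2,2-dimethyl-8-(3-methylbut-2-enyl)-2H-chromen-6-yl]-4H-chromen-4-one, via ortho-hydroxyaryl ynone 15 (not isolated), via diethylamino enaminone 16 (not isolated)
Conditions: PdCl2(PPh3)2 (5 mol %), CO (10 bar), degassed Et2NH, 100 °C (autoclave), no copper salt
Reagents that add atoms: diethylamine, CCNCC (its atoms are held only in intermediate 16 and leave again on ring closure)
Why: The divalent palladium precatalyst PdCl2(PPh3)2 is reduced in the flask to zerovalent palladium, which inserts into the C–I bond of 3; CO insertion gives the aroyl–palladium species, and copper-free coupling with amine-deprotonated 13 delivers ynone 15 (C4a–C4 and C4–C3). Diethylamine then adds in conjugate fashion to 15 to give enaminone 16, and the ortho phenol oxygen displaces the amine at C2 by addition–elimination to form O1–C2. The closest known reaction type is the palladium-catalysed carbonylative annulation of ortho-iodophenols with terminal arylacetylenes in a secondary amine, which gives flavones. Ring C closes in a 6-endo mode (6-endo-trig on the enaminone, formally 6-endo-dig on the ynone), and no stereocenter is formed. The step needs 6-endo closure over 5-exo closure (aurone) and carbonylative over direct coupling (2-arylbenzofuran): the first is secured by the secondary amine, which turns the ynone into an enaminone that is attacked only at C2, the second by CO pressure and the absence of copper. The phenol next to iodine is the only free OH in either partner, so only one ring can close.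

Step 9
Reactants: 17 5,7-bis(methoxymethoxy)-2-[5-(methoxymethoxy)-2,2-dimethyl-8-(3-methylbut-2-enyl)-2H-chromen-6-yl]-4H-chromen-4-one
Product: 18 (2S)-5,7-bis(methoxymethoxy)-2-[5-(methoxymethoxy)-2,2-dimethyl-8-(3-methylbut-2-enyl)-2H-chromen-6-yl]-2,3-dihydro-4H-chromen-4-one
Conditions: Cu(OAc)2·H2O (5 mol %), (S)-DTBM-SEGPHOS (5.5 mol %), (EtO)2MeSiH (2 equiv), t-BuOH (1.5 equiv), toluene, 0 °C to rt
Reagents that add atoms: none
Why: Asymmetric conjugate reduction by a bisphosphine-ligated monovalent copper hydride, a reaction known for chromones and β-substituted cyclic enones: hydride is delivered to C2 from the face selected by the chiral bisphosphine, which sets 2S, and t-BuOH protonates the copper enolate at C3 before it can open ring C; the electron-rich prenyl and pyran alkenes are not acceptors for the nucleophilic hydride.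

Step 10
Reactants: 18 (2S)-5,7-bis(methoxymethoxy)-2-[5-(methoxymethoxy)-2,2-dimethyl-8-(3-methylbut-2-enyl)-2H-chromen-6-yl]-2,3-dihydro-4H-chromen-4-one
Product: 19 target
Conditions: HCl (ca. 1 M in MeOH), MeOH, rt to 40 °C
Reagents that add atoms: none
Why: Acid-catalysed transacetalization of the three MOM ethers to methanol (acetal cleavage); C2 is not epimerized under mild acid, and the prenyl group cannot cyclize onto a phenol because it is flanked by the pyran oxygen and an aromatic CH.

**Compound list**
1 | phloroglucinol (benzene-1,3,5-triol) | Oc1cc(O)cc(O)c1 | starting material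
2 | 3,5-bis(methoxymethoxy)phenol | COCOc1cc(O)cc(OCOC)c1 | intermediate
3 | 2-iodo-3,5-bis(methoxymethoxy)phenol | COCOc1cc(O)c(I)c(OCOC)c1 | intermediate
4 | 2,4-dihydroxybenzaldehyde | O=Cc1ccc(O)cc1O | starting material
5 | 3-methylbut-2-enal | CC(C)=CC=O | starting material
6 | ortho-quinone methide, 2-hydroxy-3-(3-methylbut-2-enylidene)-4-oxocyclohexa-1,5-diene-1-carbaldehyde (not isolated) | CC(C)=CC=C1C(=O)C=CC(C=O)=C1O | intermediate
7 | 5-hydroxy-2,2-dimethyl-2H-chromene-6-carbaldehyde | CC1(C)C=Cc2c(O1)ccc(C=O)c2O | intermediate
8 | 1-bromo-3-methylbut-2-ene | CC(C)=CCBr | starting material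
9 | 2,2-dimethyl-5-(3-methylbut-2-enyloxy)-2H-chromene-6-carbaldehyde | CC(C)=CCOc1c(C=O)ccc2OC(C)(C)C=Cc12 | intermediate
10 | ortho-dienone, 2,2-dimethyl-6-(2-methylbut-3-en-2-yl)-5-oxo-5,6-dihydro-2H-chromene-6-carbaldehyde (racemic, not isolated) | C=CC(C)(C)C1(C=O)C=CC2=C(C=CC(C)(C)O2)C1=O | intermediate
11 | 5-hydroxy-2,2-dimethyl-8-(3-methylbut-2-enyl)-2H-chromene-6-carbaldehyde | CC(C)=CCc1cc(C=O)c(O)c2c1OC(C)(C)C=C2 | intermediate
12 | 5-(methoxymethoxy)-2,2-dimethyl-8-(3-methylbut-2-enyl)-2H-chromene-6-carbaldehyde | CC(C)=CCc1cc(C=O)c(OCOC)c2c1OC(C)(C)C=C2 | intermediate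
13 | 6-ethynyl-5-(methoxymethoxy)-2,2-dimethyl-8-(3-methylbut-2-enyl)-2H-chromene | CC(C)=CCc1cc(C#C)c(OCOC)c2c1OC(C)(C)C=C2 | intermediate
14 | carbon monoxide | [C-]#[O+] | starting material
15 | 1-[2-hydroxy-4,6-bis(methoxymethoxy)phenyl]-3-[5-(methoxymethoxy)-2,2-dimethyl-8-(3-methylbut-2-enyl)-2H-chromen-6-yl]prop-2-yn-1-one (not isolated) | CC(C)=CCc1cc(C#CC(=O)c2c(O)cc(OCOC)cc2OCOC)c(OCOC)c2c1OC(C)(C)C=C2 | intermediate
16 | 3-(diethylamino)-1-[2-hydroxy-4,6-bis(methoxymethoxy)phenyl]-3-[5-(methoxymethoxy)-2,2-dimethyl-8-(3-methylbut-2-enyl)-2H-chromen-6-yl]prop-2-en-1-one (alkene geometry not defined, not isolated) | CCN(CC)C(=CC(=O)c1c(O)cc(OCOC)cc1OCOC)c1cc(CC=C(C)C)c2OC(C)(C)C=Cc2c1OCOC | intermediate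
17 | 5,7-bis(methoxymethoxy)-2-[5-(methoxymethoxy)-2,2-dimethyl-8-(3-methylbut-2-enyl)-2H-chromen-6-yl]-4H-chromen-4-one | CC(C)=CCc1cc(-c2cc(=O)c3c(OCOC)cc(OCOC)cc3o2)c(OCOC)c2c1OC(C)(C)C=C2 | intermediate
18 | (2S)-5,7-bis(methoxymethoxy)-2-[5-(methoxymethoxy)-2,2-dimethyl-8-(3-methylbut-2-enyl)-2H-chromen-6-yl]-2,3-dihydro-4H-chromen-4-one | CC(C)=CCc1cc([C@@H]2CC(=O)c3c(OCOC)cc(OCOC)cc3O2)c(OCOC)c2c1OC(C)(C)C=C2 | intermediate
19 | (2S)-5,7-dihydroxy-2-[5-hydroxy-2,2-dimethyl-8-(3-methylbut-2-enyl)-2H-chromen-6-yl]-2,3-dihydro-4H-chromen-4-one | CC(C)=CCc1cc([C@@H]2CC(=O)c3c(O)cc(O)cc3O2)c(O)c2c1OC(C)(C)C=C2 | target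

**Step count**
Total: 10 steps. Longest linear sequence: 8 steps (steps 3 to 10, from 4 and 5 to 19); the ring A branch (steps 1 and 2) joins at step 8.

**Steps most likely to fail**

Step 8. Oxidative addition at the electron-rich, doubly ortho-substituted C–I bond may be slow. Direct coupling without CO (ending in a benzofuran), aminocarbonylation of the aroyl–palladium species by diethylamine, or 5-exo closure may then compete. The fallback builds the same ynone without palladium or CO and sets out from 2 and 13. Phenol 2 is formylated ortho to its free OH by the magnesium-mediated Casnati–Skattebøl reaction (MgCl2, Et3N, paraformaldehyde, MeCN, reflux) to give 2-hydroxy-4,6-bis(methoxymethoxy)benzaldehyde F1. The lithium acetylide of 13 (n-BuLi, THF, −78 °C) is added to the preformed lithium phenoxide of F1 to give the racemic propargylic alcohol F2. Oxidation with MnO2 in CH2Cl2 then gives ynone 15 as an isolated compound, and Et2NH in EtOH closes ring C through enaminone 16, so the route is rejoined at 17.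

Step 9. The doubly donor-substituted vinylogous ester may be too unreactive toward the copper hydride, facial discrimination may be poor next to the ortho-substituted ring B, the copper enolate may open ring C by β-elimination of the phenoxide (loss of enantiopurity), or the ketone may be reduced further. The fallback separates reduction from stereocontrol and sets out from 17. A racemic conjugate reduction, with an achiral and more reactive copper hydride (Cu(OAc)2, 1,2-bis(diphenylphosphino)benzene, (EtO)2MeSiH, t-BuOH) or, failing that, with LiBH(s-Bu)3 in THF at −78 °C, should give the racemic tris-MOM flavanone F3. Kinetic resolution of F3 by asymmetric transfer hydrogenation (RuCl(p-cymene)[(R,R)-TsDPEN], HCO2H–Et3N) is expected to reduce the 2R enantiomer to the (2R,4R)-cis-flavan-4-ol F4, which is removed by chromatography, and to leave the 2S ketone, so the route is rejoined at 18.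

Step 5. The ortho-dienone may fragment by loss of the formyl or the allyl group instead of undergoing the second [3,3] shift, or the ether may simply cleave back to 7. The fallback introduces the prenyl group by cross-coupling and sets out from 7. Iodination para to the free OH with N-iodosuccinimide in DMF at 0 °C should give 5-hydroxy-8-iodo-2,2-dimethyl-2H-chromene-6-carbaldehyde F5, and MOM protection (NaH, MOMCl, DMF) gives 8-iodo-5-(methoxymethoxy)-2,2-dimethyl-2H-chromene-6-carbaldehyde F6. Stille coupling of F6 with tributyl(3-methylbut-2-enyl)stannane (Pd(PPh3)4, DMF, 90 °C) then installs the linear prenyl group, so the route is rejoined at 12.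

**Further compounds**
F1 | step 8 | 2-hydroxy-4,6-bis(methoxymethoxy)benzaldehyde | COCOc1cc(O)c(C=O)c(OCOC)c1
F2 | step 8 | 1-[2-hydroxy-4,6-bis(methoxymethoxy)phenyl]-3-[5-(methoxymethoxy)-2,2-dimethyl-8-(3-methylbut-2-enyl)-2H-chromen-6-yl]prop-2-yn-1-ol (racemic) | CC(C)=CCc1cc(C#CC(O)c2c(O)cc(OCOC)cc2OCOC)c(OCOC)c2c1OC(C)(C)C=C2
F3 | step 9 | racemic 5,7-bis(methoxymethoxy)-2-[5-(methoxymethoxy)-2,2-dimethyl-8-(3-methylbut-2-enyl)-2H-chromen-6-yl]-2,3-dihydro-4H-chromen-4-one | CC(C)=CCc1cc(C2CC(=O)c3c(OCOC)cc(OCOC)cc3O2)c(OCOC)c2c1OC(C)(C)C=C2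
F4 | step 9 | (2R,4R)-5,7-bis(methoxymethoxy)-2-[5-(methoxymethoxy)-2,2-dimethyl-8-(3-methylbut-2-enyl)-2H-chromen-6-yl]-3,4-dihydro-2H-chromen-4-ol | CC(C)=CCc1cc([C@H]2C[C@@H](O)c3c(OCOC)cc(OCOC)cc3O2)c(OCOC)c2c1OC(C)(C)C=C2
F5 | step 5 | 5-hydroxy-8-iodo-2,2-dimethyl-2H-chromene-6-carbaldehyde | CC1(C)C=Cc2c(O1)c(I)cc(C=O)c2O
F6 | step 5 | 8-iodo-5-(methoxymethoxy)-2,2-dimethyl-2H-chromene-6-carbaldehyde | COCOc1c(C=O)cc(I)c2OC(C)(C)C=Cc12
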